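**Retrosynthetic overview**
- Target 15 ⇐ tetrapivalate 14 by methanolysis of four aryl pivalates, which mask both resorcinol rings as non-nucleophilic arenes during the fragment union.
- 14 ⇐ phenol 11 + racemic p-hydroxybenzylic alcohol 7: the aryl–CH bond is made by a chiral-phosphoric-acid-catalysed, enantioconvergent ortho-Friedel–Crafts addition to the p-quinone methide 12.
- Enabling feature: the stereogenic CH is the benzylic carbon para to the free OH of the 4-hydroxy-3-methoxyphenyl ring, so it can become the exocyclic carbon of a p-quinone methide. The aryl carbon it bonds to is the CH ortho to the free OH of the 2-methoxyphenol ring of the stilbene, so the catalyst can hold both partners by these two OH groups.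
- 7 ⇐ benzylic zinc reagent from 4-methylresorcinol dipivalate + O-TBS-vanillin; 11 ⇐ Heck coupling of 5-bromoresorcinol dipivalate with 2-methoxy-4-vinylphenol.
- No ring is formed in the route: all five benzene rings come from commercial arenes.

Key step: step 7

Assumption: the sense of induction of a BINOL-derived phosphoric acid cannot be assigned with confidence for this p-quinone methide; the TRIP enantiomer that favours (S)-14 is chosen by a test run.
Assumption: aldehyde 4 is taken as commercial; otherwise it is one silylation (TBSCl, imidazole) from vanillin.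

**Route**

Step 1
Reactants: 1 4-methylbenzene-1,3-diol
Product: 2 4-methyl-1,3-phenylene bis(2,2-dimethylpropanoate)
Conditions: PivCl (2.4 equiv), Et3N (3 equiv), DMAP (cat.), CH2Cl2, 0 °C to rt
Reagents that add atoms: pivaloyl chloride, CC(C)(C)C(=O)Cl
Why: DMAP-catalysed O-acylation should cap both phenols as pivalates, which deactivate this resorcinol ring for step 7 and tolerate the organozinc chemistry of step 3.

Step 2
Reactants: 2 4-methyl-1,3-phenylene bis(2,2-dimethylpropanoate)
Product: 3 4-(bromomethyl)-1,3-phenylene bis(2,2-dimethylpropanoate)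
Conditions: NBS (1.05 equiv), AIBN (5 mol%), PhCF3, 85 °C
Reagents that add atoms: N-bromosuccinimide, O=C1CCC(=O)N1Br
Why: Wohl–Ziegler radical bromination should take place at the benzylic methyl group because the two acyloxy groups disfavour electrophilic ring bromination.

Step 3
Reactants: 3 4-(bromomethyl)-1,3-phenylene bis(2,2-dimethylpropanoate); 4 4-[(tert-butyldimethylsilyl)oxy]-3-methoxybenzaldehyde
Product: 6 rac-4-{2-[4-(tert-butyldimethylsilyloxy)-3-methoxyphenyl]-2-hydroxyethyl}-1,3-phenylene bis(2,2-dimethylpropanoate), via [2,4-bis(2,2-dimethylpropanoyloxy)benzyl]zinc bromide 5 (not isolated)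
Conditions: Zn dust (activated, 1.5 equiv), LiCl, THF, 0 °C; then 4, MgCl2, THF, 0 °C to rt; sat. aq. NH4Cl
Reagents that add atoms: none
Why: LiCl-promoted zinc insertion should give an ester-tolerant benzylic zinc reagent that adds 1,2 to the aldehyde (two-stage Barbier-type organozinc addition, accelerated by the magnesium salt); the carbinol centre is formed racemic, which is all that step 7 requires.

Step 4
Reactants: 6 rac-4-{2-[4-(tert-butyldimethylsilyloxy)-3-methoxyphenyl]-2-hydroxyethyl}-1,3-phenylene bis(2,2-dimethylpropanoate)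
Product: 7 rac-4-[2-hydroxy-2-(4-hydroxy-3-methoxyphenyl)ethyl]-1,3-phenylene bis(2,2-dimethylpropanoate)
Conditions: HF·pyridine, pyridine, THF, 0 °C
Reagents that add atoms: none
Why: Buffered fluoride cleavage of the aryl silyl ether (desilylation) should free the phenol without touching the aryl pivalates or ionising the acid-sensitive p-hydroxybenzylic alcohol.

Step 5
Reactants: 8 5-bromobenzene-1,3-diol
Product: 9 5-bromo-1,3-phenylene bis(2,2-dimethylpropanoate)
Conditions: PivCl (2.4 equiv), Et3N (3 equiv), DMAP (cat.), CH2Cl2, 0 °C to rt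
Reagents that add atoms: pivaloyl chloride, CC(C)(C)C(=O)Cl
Why: DMAP-catalysed O-acylation should give the dipivalate, which later makes the second resorcinol ring and the neighbouring alkene carbon poor nucleophiles in step 7.

Step 6
Reactants: 9 5-bromo-1,3-phenylene bis(2,2-dimethylpropanoate); 10 2-methoxy-4-vinylphenol
Product: 11 5-[(E)-2-(4-hydroxy-3-methoxyphenyl)ethenyl]-1,3-phenylene bis(2,2-dimethylpropanoate)
Conditions: Pd(OAc)2 (3 mol%), P(o-tol)3 (9 mol%), Et3N (2 equiv), BHT (cat.), DMF, 90 °C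
Reagents that add atoms: none
Why: Mizoroki–Heck arylation of the terminal vinyl carbon should give the E-alkene through syn-carbopalladation and syn-β-hydride elimination, the free phenol being tolerated.

Step 7
Reactants: 7 rac-4-[2-hydroxy-2-(4-hydroxy-3-methoxyphenyl)ethyl]-1,3-phenylene bis(2,2-dimethylpropanoate); 11 5-[(E)-2-(4-hydroxy-3-methoxyphenyl)ethenyl]-1,3-phenylene bis(2,2-dimethylpropanoate)
Product: 14 4-[(2S)-2-{5-[(E)-2-(3,5-bis(2,2-dimethylpropanoyloxy)phenyl)ethenyl]-2-hydroxy-3-methoxyphenyl}-2-(4-hydroxy-3-methoxyphenyl)ethyl]-1,3-phenylene bis(2,2-dimethylpropanoate), via para-quinone methide 12 (not isolated), via cyclohexadienone adduct 13 (not isolated)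
Conditions: TRIP (10 mol%; the antipode that gives (S)-14), 11 (3 equiv), 5 Å MS, toluene, 35 °C, 7 added by syringe pump over 10 h; excess 11 recovered
Reagents that add atoms: none
Why: TRIP ionises racemic 7 with loss of water, helped by the para-OH, to the planar p-quinone methide 12 (both exocyclic alkene isomers, in equilibrium with 7 and its O-adducts), then holds 12 by P–OH···O=C and phenol 11 by P=O···H–O so that the CH ortho to the OH of 11 attacks the exocyclic carbon (1,6-addition) to give dienone 13, which tautomerises to the phenol 14. The closest known reaction type is the chiral-phosphoric-acid-catalysed enantioconvergent Friedel–Crafts arylation of p-quinone methides made in situ from racemic p-hydroxybenzylic alcohols by naphthols or phenols. No ring is closed. The one new stereocentre is controlled by the catalyst, which exposes a single face of the prochiral exocyclic carbon in the doubly hydrogen-bonded transition state, so both enantiomers of 7 and both isomers of 12 are funnelled into (S)-14. The step needs site selectivity in 11 and cross- over self-alkylation: the second ortho position of 11 carries OMe and the para position the styryl group, the four pivalates make both resorcinol rings and the adjoining alkene carbon poor nucleophiles, O-alkylation is reversible under the acid, and the free ortho CH of the guaiacyl ring in 7 and 14 is outcompeted by adding 7 slowly to 3 equiv of recoverable 11.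

Step 8
Reactants: 14 4-[(2S)-2-{5-[(E)-2-(3,5-bis(2,2-dimethylpropanoyloxy)phenyl)ethenyl]-2-hydroxy-3-methoxyphenyl}-2-(4-hydroxy-3-methoxyphenyl)ethyl]-1,3-phenylene bis(2,2-dimethylpropanoate)
Product: 15 4-[(2S)-2-{5-[(E)-2-(3,5-dihydroxyphenyl)ethenyl]-2-hydroxy-3-methoxyphenyl}-2-(4-hydroxy-3-methoxyphenyl)ethyl]benzene-1,3-diol
Conditions: NaOMe (8 equiv), degassed MeOH/THF, Ar, 0 °C to rt; AcOH quench
Reagents that add atoms: none
Why: Zemplén-type transesterification should remove all four aryl pivalates as methyl pivalate, while the non-acidic benzylic CH stereocentre and the E-alkene are untouched under the oxygen-free basic conditions.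

**Compound list**
1 | 4-methylbenzene-1,3-diol | Cc1ccc(O)cc1O | starting material
2 | 4-methyl-1,3-phenylene bis(2,2-dimethylpropanoate) | Cc1ccc(OC(=O)C(C)(C)C)cc1OC(=O)C(C)(C)C | intermediate
3 | 4-(bromomethyl)-1,3-phenylene bis(2,2-dimethylpropanoate) | BrCc1ccc(OC(=O)C(C)(C)C)cc1OC(=O)C(C)(C)C | intermediate
4 | 4-[(tert-butyldimethylsilyl)oxy]-3-methoxybenzaldehyde | COc1cc(C=O)ccc1O[Si](C)(C)C(C)(C)C | starting material
5 | [2,4-bis(2,2-dimethylpropanoyloxy)benzyl]zinc bromide (not isolated) | Br[Zn]Cc1ccc(OC(=O)C(C)(C)C)cc1OC(=O)C(C)(C)C | intermediate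
6 | rac-4-{2-[4-(tert-butyldimethylsilyloxy)-3-methoxyphenyl]-2-hydroxyethyl}-1,3-phenylene bis(2,2-dimethylpropanoate) | COc1cc(C(O)Cc2ccc(OC(=O)C(C)(C)C)cc2OC(=O)C(C)(C)C)ccc1O[Si](C)(C)C(C)(C)C | intermediate
7 | rac-4-[2-hydroxy-2-(4-hydroxy-3-methoxyphenyl)ethyl]-1,3-phenylene bis(2,2-dimethylpropanoate) | COc1cc(C(O)Cc2ccc(OC(=O)C(C)(C)C)cc2OC(=O)C(C)(C)C)ccc1O | intermediate
8 | 5-bromobenzene-1,3-diol | Oc1cc(O)cc(Br)c1 | starting material
9 | 5-bromo-1,3-phenylene bis(2,2-dimethylpropanoate) | Brc1cc(OC(=O)C(C)(C)C)cc(OC(=O)C(C)(C)C)c1 | intermediate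
10 | 2-methoxy-4-vinylphenol | C=Cc1ccc(O)c(OC)c1 | starting material
11 | 5-[(E)-2-(4-hydroxy-3-methoxyphenyl)ethenyl]-1,3-phenylene bis(2,2-dimethylpropanoate) | COc1cc(/C=C/c2cc(OC(=O)C(C)(C)C)cc(OC(=O)C(C)(C)C)c2)ccc1O | intermediate
12 | 4-[2-(3-methoxy-4-oxocyclohexa-2,5-dien-1-ylidene)ethyl]-1,3-phenylene bis(2,2-dimethylpropanoate), p-quinone methide, mixture of exocyclic alkene isomers (not isolated) | COC1=CC(=CCc2ccc(OC(=O)C(C)(C)C)cc2OC(=O)C(C)(C)C)C=CC1=O | intermediate
13 | cyclohexa-2,4-dienone tautomer of 14, the first C–C adduct; benzylic carbon already in the spatial arrangement of 14 (CIP descriptor R in this tautomer), ring CH as a mixture of epimers (not isolated) | COc1cc([C@H](Cc2ccc(OC(=O)C(C)(C)C)cc2OC(=O)C(C)(C)C)C2C=C(/C=C/c3cc(OC(=O)C(C)(C)C)cc(OC(=O)C(C)(C)C)c3)C=C(OC)C2=O)ccc1O | intermediate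
14 | 4-[(2S)-2-{5-[(E)-2-(3,5-bis(2,2-dimethylpropanoyloxy)phenyl)ethenyl]-2-hydroxy-3-methoxyphenyl}-2-(4-hydroxy-3-methoxyphenyl)ethyl]-1,3-phenylene bis(2,2-dimethylpropanoate) | COc1cc([C@H](Cc2ccc(OC(=O)C(C)(C)C)cc2OC(=O)C(C)(C)C)c2cc(/C=C/c3cc(OC(=O)C(C)(C)C)cc(OC(=O)C(C)(C)C)c3)cc(OC)c2O)ccc1O | intermediate
15 | 4-[(2S)-2-{5-[(E)-2-(3,5-dihydroxyphenyl)ethenyl]-2-hydroxy-3-methoxyphenyl}-2-(4-hydroxy-3-methoxyphenyl)ethyl]benzene-1,3-diol | COc1cc([C@H](Cc2ccc(O)cc2O)c2cc(/C=C/c3cc(O)cc(O)c3)cc(OC)c2O)ccc1O | target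

**Step count**
Total steps: 8. Longest linear sequence: 6 steps (1, 2, 3, 4, 7, 8); steps 5 and 6 form the second branch.

**Steps most likely to fail**

Step 7 (key step). Three processes may spoil it. The first is alkylation by 12 at the wrong site: the stilbene alkene of 11, or the free ortho position of the guaiacyl ring of 7 or 14. The second is loss of a proton from 12 to give the conjugated hydroxystilbene. The third is weak facial discrimination, because the exocyclic carbon of 12 carries only H and a CH2Ar group. The fallback is a nickel-catalysed enantioconvergent Negishi arylation of a racemic secondary benzylic electrophile, in which the site is fixed by a carbon–zinc bond and the configuration by the chiral nickel catalyst; it sets out from 11 and 6 and returns at 14. Phenol 11 would be iodinated at its only free position ortho to OH (NIS, cat. TsOH, MeCN, 0 °C) to give 5-[(E)-2-(4-hydroxy-3-iodo-5-methoxyphenyl)ethenyl]-1,3-phenylene bis(2,2-dimethylpropanoate) F1. Silylation (TBSCl, imidazole, DMF) should give 5-{(E)-2-[4-(tert-butyldimethylsilyloxy)-3-iodo-5-methoxyphenyl]ethenyl}-1,3-phenylene bis(2,2-dimethylpropanoate) F2, and zinc insertion (Zn, LiCl, THF, 25–40 °C) the corresponding arylzinc iodide F3, used in solution. In parallel, 6 would be converted (MsCl, Et3N, CH2Cl2, −40 °C) into the racemic benzylic methanesulfonate F4, which LiI should turn in the flask into the racemic benzylic iodide F5. NiBr2·glyme and a chiral bis(oxazoline) ligand (CH2Cl2/THF, −45 °C) should then couple F5 with F3 through a benzylic radical to the (S)-configured bis(silyl ether) of 14 F6, the ligand enantiomer being chosen for that configuration. Desilylation with HF·pyridine, as in step 4, returns the route to 14.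

Step 3. Wurtz-type homocoupling during zinc insertion, transfer of the ortho pivaloyl group to the metal alkoxide, or sluggish addition to the electron-rich aldehyde may erode the yield. The fallback is a Corey–Seebach umpolung that reverses the polarity of the two partners; it sets out from 4 and 3 and returns at 6. Aldehyde 4 would be converted (propane-1,3-dithiol, cat. I2, CH2Cl2) into 2-[4-(tert-butyldimethylsilyloxy)-3-methoxyphenyl]-1,3-dithiane F7 and deprotonated (n-BuLi, THF, −78 °C) to the 2-lithio-1,3-dithiane F8. Alkylation with bromide 3 at −78 °C should give the 2-aryl-2-benzyl-1,3-dithiane F9. Unmasking (MeI, CaCO3, aq. MeCN, 45 °C) should give 4-{2-[4-(tert-butyldimethylsilyloxy)-3-methoxyphenyl]-2-oxoethyl}-1,3-phenylene bis(2,2-dimethylpropanoate) F10, and NaBH4 (MeOH/THF, 0 °C) reduces it to 6.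

Step 6. Polymerisation of the vinylphenol 10 at 90 °C and amine-mediated pivaloyl transfer to its free OH may compete with the coupling. The fallback reverses the roles of the Heck partners, so that the alkene is not a phenol and the halide is a more reactive iodide; it sets out from 9 and returns at 11. A Stille coupling of 9 with tributyl(vinyl)stannane (Pd(PPh3)4, toluene, 100 °C) should give 5-ethenyl-1,3-phenylene bis(2,2-dimethylpropanoate) F11. A Heck reaction of F11 with commercial 4-iodo-2-methoxyphenol (Pd(OAc)2, Et3N, DMF, 70 °C) then gives 11.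

**Further compounds**
F1 | step 7 | 5-[(E)-2-(4-hydroxy-3-iodo-5-methoxyphenyl)ethenyl]-1,3-phenylene bis(2,2-dimethylpropanoate) | COc1cc(/C=C/c2cc(OC(=O)C(C)(C)C)cc(OC(=O)C(C)(C)C)c2)cc(I)c1O
F2 | step 7 | 5-{(E)-2-[4-(tert-butyldimethylsilyloxy)-3-iodo-5-methoxyphenyl]ethenyl}-1,3-phenylene bis(2,2-dimethylpropanoate) | COc1cc(/C=C/c2cc(OC(=O)C(C)(C)C)cc(OC(=O)C(C)(C)C)c2)cc(I)c1O[Si](C)(C)C(C)(C)C
F3 | step 7 | arylzinc iodide from F2 (zinc in place of iodine on the ring) | COc1cc(/C=C/c2cc(OC(=O)C(C)(C)C)cc(OC(=O)C(C)(C)C)c2)cc([Zn]I)c1O[Si](C)(C)C(C)(C)C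
F4 | step 7 | rac-4-{2-[4-(tert-butyldimethylsilyloxy)-3-methoxyphenyl]-2-(methanesulfonyloxy)ethyl}-1,3-phenylene bis(2,2-dimethylpropanoate) | COc1cc(C(OS(C)(=O)=O)Cc2ccc(OC(=O)C(C)(C)C)cc2OC(=O)C(C)(C)C)ccc1O[Si](C)(C)C(C)(C)C
F5 | step 7 | rac-4-{2-[4-(tert-butyldimethylsilyloxy)-3-methoxyphenyl]-2-iodoethyl}-1,3-phenylene bis(2,2-dimethylpropanoate) | COc1cc(C(I)Cc2ccc(OC(=O)C(C)(C)C)cc2OC(=O)C(C)(C)C)ccc1O[Si](C)(C)C(C)(C)C
F6 | step 7 | (S)-configured bis(tert-butyldimethylsilyl) ether of 14 | COc1cc([C@H](Cc2ccc(OC(=O)C(C)(C)C)cc2OC(=O)C(C)(C)C)c2cc(/C=C/c3cc(OC(=O)C(C)(C)C)cc(OC(=O)C(C)(C)C)c3)cc(OC)c2O[Si](C)(C)C(C)(C)C)ccc1O[Si](C)(C)C(C)(C)C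
F7 | step 3 | 2-[4-(tert-butyldimethylsilyloxy)-3-methoxyphenyl]-1,3-dithiane | COc1cc(C2SCCCS2)ccc1O[Si](C)(C)C(C)(C)C
F8 | step 3 | 2-lithio-2-[4-(tert-butyldimethylsilyloxy)-3-methoxyphenyl]-1,3-dithiane | COc1cc(C2([Li])SCCCS2)ccc1O[Si](C)(C)C(C)(C)C
F9 | step 3 | 4-({2-[4-(tert-butyldimethylsilyloxy)-3-methoxyphenyl]-1,3-dithian-2-yl}methyl)-1,3-phenylene bis(2,2-dimethylpropanoate) | COc1cc(C2(Cc3ccc(OC(=O)C(C)(C)C)cc3OC(=O)C(C)(C)C)SCCCS2)ccc1O[Si](C)(C)C(C)(C)C
F10 | step 3 | 4-{2-[4-(tert-butyldimethylsilyloxy)-3-methoxyphenyl]-2-oxoethyl}-1,3-phenylene bis(2,2-dimethylpropanoate) | COc1cc(C(=O)Cc2ccc(OC(=O)C(C)(C)C)cc2OC(=O)C(C)(C)C)ccc1O[Si](C)(C)C(C)(C)C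
F11 | step 6 | 5-ethenyl-1,3-phenylene bis(2,2-dimethylpropanoate) | C=Cc1cc(OC(=O)C(C)(C)C)cc(OC(=O)C(C)(C)C)c1
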